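The numbers are invented; the rest is arithmetic.

You cannot follow E on a single peak: free E, L.E and Z pass into one another, and that group leaks away to J and X.

    E → J (k1 = 0.011 s⁻¹)
    L + E → X (k2 = 0.35 L mol⁻¹ s⁻¹)
    L.E ⇌ Z (K3 = 0.61, k3 = 0.0041 s⁻¹)
    L + E ⇌ L.E (K4 = 13 L mol⁻¹, k4 = 0.76 L mol⁻¹ s⁻¹)

all flasks: L 0.13 M; time 2.5 min

| flask | E |
|---|---|
| violet | 0.100 M |
| grey | 0.130 M |
| teal | 0.0780 M |

- which of the two there is more of at the end, violet (L.E / X)
- which of the two there is more of at the end, grey (L.E / X)
- which of the two there is more of at the end, teal (L.E / X)
- amount of L.E at the end, in percent of the L charged, violet
- amount of L.E at the end, in percent of the L charged, grey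
- amount of L.E at the end, in percent of the L charged, teal

Take the lines in order. By that step alone, E falls to J with a half-life of 1.1 min, shorter than the run of 2.5 min, so this leak counts. But X takes more: at the start of violet, E goes to X faster than to J, by a ratio of 4.1. Both leaks draw on free E, and L.E and Z hide it from them. At the start of violet, L.E comes to balance with a half-life of 0.0495 min, and Z follows with 1.07 min, less comfortably but still shorter than the run.

So I call free E, L.E and Z together the live part of the E charge, and I treat them as balanced, a pre-equilibrium assumed for the reckoning. My reckoning then needs one number. 0.858 min⁻¹ is the drain constant: the leak of a free E, to J and X together, over the number of live forms per free E, with L put at half its charge. With L held by hand at that mean, my estimate is a plain exponential, so I reckon that 11.7% of the E charge stays live at the end.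

But L is a falling curve, not a mean. With L at its whole charge the live part comes to 10.3%, and at a quarter of it to 13.6%, and my estimate carries that spread. With L held at the mean, the E charge does not enter the estimate, so I carry the same fraction to grey and teal.

At that mean, I reckon that L.E holds 35.8% of the live part. Taken on the L charge, that gives me 3.22% in violet, 4.19% in grey and 2.52% in teal. The E that leaked gives X 45.8% in violet, 14.2 times my L.E there. In my reckoning the E charge scales both alike, so X leads in grey and teal too.

The forecast names X in violet, X in grey and X in teal. It puts L.E lower than I do, at 1.9%, 2.6% and 1.3%, reasoning that “little L.E survives while X has kept accumulating”.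

X leads in violet, grey and teal, as forecast, and L.E ends at 2.99%, 3.69% and 2.40%. In violet, L.E relaxes with a half-life of 0.108 min at the end, shorter than the run. Free E, L.E and Z in violet add up to 12.1% of the E charge, against the 11.7% from the drain constant. A neighbour of violet with 0.33 M of L, put at its closing fraction in the drain constant, gives 9.38% live, and that flask holds 11.0%.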